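## Structural features

The target is an achiral, unsymmetrical biflavonoid. A flavonol unit (3,7-dihydroxy-2-(4-methoxyphenyl)chromen-4-one; unprimed locants, anisyl ring primed) is bonded through C6 to C3''' of the 4-methoxyphenyl ring of a 5''-hydroxy-7''-methoxyflavone unit (chromenone double-primed, aryl ring triple-primed). There is no stereocentre, and the biaryl axis, flanked only by 7-OH and 4'''-OMe, is not expected to be configurationally stable, so nothing stereochemical has to be controlled. The fragile parts are the two 4-pyranone rings (opened by hot alkali and hard nucleophiles), the flavone C3''–H (removed by amide bases), the enolic 3-OH (a chelator whose anion autoxidises) and the three methyl ethers, which must stay while 3-OH, 7-OH and 5''-OH end up free. The real difficulty is the position of the biaryl bond: ring A of the flavonol has oxygen at C7 only, substitution of such a ring favours C8, and the C6–C3''' bond is a hindered biaryl bond with an oxygen substituent ortho on each side. The key step uses the fact that C6 (aryl-bearing) and C7 (oxygen-bearing) are neighbours in ring A and that ring A shares the C4a–C8a bond with the 3-oxygenated 4-pyranone ring C. Ring A is therefore made last, by bonding a ketene carbon (future C7, attached through C8 to C8a) to the distal carbon of an (E)-styryl group (future C6, attached through C5 to C4a). The biaryl bond then enters as the ordinary aryl–alkene bond of a styrene, and ring C with its 3-oxygen and anisyl group, as well as the whole flavone unit, can be complete before ring A exists.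

## Logic of the disconnections

**21 from 20.** The O–CH2Ph bond on O3 is cut. The enolic 3-OH is masked as a benzyl ether from step 2 to the end because it chelates palladium and its anion autoxidises. The forward hydrogenolysis must remove one benzyl group without reducing the two chromenone C2=C3 bonds.

**20 from 19.** The two acetyl–oxygen bonds on O7 and O5'' are cut. These acetates are not chosen protecting groups but the form in which the ring closure delivers the phenols. The forward methanolysis must be mild enough to leave both pyranone rings closed.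

**19 from 15 (key disconnection).** The C6–C7 bond of ring A is cut and C7 is returned to the carboxylic acid level. Ring A opens to a CH2CO2H group on C8a and an (E)-2-arylethenyl group on C4a of a fully substituted 4-pyranone. Cutting here replaces the hindered C6–C3''' biaryl bond by an aryl–vinyl bond and makes the 6-aryl-7-oxy pattern a consequence of connectivity. The forward step must form the ketene and close it faster than the acid loses CO2, and it needs the E alkene.

**15 from 14.** The O–C(CH3)3 bond is cut. The free acid is a vinylogous β-keto acid, so it is released only just before use. The tert-butyl ester is inert to the coupling conditions and is removed by acid, which spares the benzyl ether. The acidolysis must not protonate the alkene.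

**14 from 7 and 13.** The C4a–C5 bond (pyranone C3 to the alkene) is cut, a Heck disconnection that splits the molecule into two halves of similar size and gives the E alkene directly. 13 is used with its 5''-OH free, because no strong base follows the union. The forward step asks a tetrasubstituted alkenyl iodide, flanked by a carbonyl group and an acidic CH2, to insert an alkene without enolate side reactions, hence a tertiary amine as base.

**7 from 6.** The C7–C8 bond is cut (ester carbon from the lateral carbon). The carboxyl carbon is introduced here, on a small pyranone whose methyl group is the only acidic site. Doing it after the union would expose the flavone C3''–H, the phenol and a second pyranone to an amide base. The forward step needs C- and not O-acylation and a vinyl iodide that tolerates the base.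

**6 from 5.** The C3–I bond is cut. Iodination comes before carboxylation so that the electrophile meets no active methylene group, and C3 is the only unsubstituted carbon of the pyranone. The forward step must prefer this carbon to the anisyl ring.

**5 from 3 and 4.** The C2–C1' bond (pyranone C6 to the anisyl ring) is cut. The halide is a vinylogous acyl bromide and should cross-couple readily.

**3 from 2, and 2 from 1.** The O–benzyl bond and then the C6–Br bond are cut. The free enolic OH of 1 directs bromination to its ortho carbon, so bromination must precede benzylation.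

**13 from 12.** The aryl–vinyl bond is cut; the bromine is carried in from 8 and becomes the vinyl group by cross-coupling.

**12 from 11, and 11 from 10 and 9.** The O1''–C2'' bond is cut (cyclodehydration), then the bond between the acetyl carbon of 10 (future C3'') and the aroyl carbon (future C2''). Because 10 is symmetrical, either phenol closes to the same product. The acylation must go on carbon, which the polylithiated ketone ensures.

**9 from 8.** The C–Cl bond is cut; the acid is activated for the acylation.

## Other disconnections considered

**Alternative 1:** The cut removes three ring-A bonds (C8–C8a, C6–C7 and C4a–C8a), so that ring A is assembled from the 2-arylcyclobutenone A2 and the siloxyalkyne A3.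
- **Forward step:** heating A2 with A3 in a Danheiser-type benzannulation. A2 opens to an arylvinylketene, A3 adds by [2+2], the new cyclobutenone opens and a six-electron closure gives the resorcinol monosilyl ether A1, with free OH on C8a and the silyl ether on C7.
- **In favour:** the cascade is a known reaction type under neutral thermal conditions. The two ring-A oxygens emerge differentiated, and the aryl group is placed next to O7 by connectivity.
- **Against:** A2 is a strained, non-commercial cyclobutenone that would itself need a cross-coupling of a 3'''-haloflavone with a cyclobutenone equivalent. After A1 the whole of ring C is still missing: C-acylation at C4a in competition with C8, a flavonol annulation, desilylation, and a selective 5''-O-demethylation, since A1 carries a 5'',7''-dimethyl ether.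
- **Comparison:** on structure the two plans are equal, since both build ring A and fix the 6,7-pattern by connectivity. On mechanism Alternative 1 is better, because its key step rests on closer precedent and has no decarboxylation channel. On step economy it is worse, with at least five steps after the key step against two in the chosen plan, and a late differentiation of methyl ethers that the chosen plan never needs.

**Alternative 2:** The cut is the C2''=C3'' bond of the flavone unit, leading back to the acylmethylenephosphorane A5, which carries the aroyl ester of the complete flavonol-bearing benzoic acid on the neighbouring phenol oxygen.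
- **Forward step:** heating A5 gives an intramolecular Wittig olefination of the ester carbonyl and closes flavone ring C to give A4.
- **In favour:** the conditions are neutral and the reaction type is known for flavones. The two halves are joined by a simple ester formation, and A4 is one hydrogenolysis from 21, which is one step shorter after the key step than the chosen plan.
- **Against:** the ring that is closed is the least problematic one; the chosen route makes it in two classical steps from 9 and 10. The C6–C3''' biaryl bond and the ring-A regiochemistry are left to separate chemistry, in practice a hindered biaryl cross-coupling on a 6-haloflavonol. A5 needs an α-haloketone, a phosphonium salt and the acylation of a hindered phenol with a large acid, and an ester carbonyl is a reluctant Wittig acceptor.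
- **Comparison:** on mechanism and precedent of the key step Alternative 2 is the better plan, and on the endgame it is shorter. On structure it is weaker, because its key step does not touch the feature that makes the target difficult. On total step count it is expected to be longer, since both halves and a biaryl coupling must precede A5.

**Alternative 3:** The cut removes the O1–C2 bond and the C3–OH bond of the flavonol, leading back to the 2'-hydroxychalcone A7.
- **Forward step:** alkaline H2O2 (Algar–Flynn–Oyamada oxidation) converts A7 into the flavonol A6.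
- **In favour:** this is the classical flavonol synthesis. The 3-OH is delivered free, so no protecting group is needed on O3. A7 would come from a Claisen–Schmidt condensation with 4-methoxybenzaldehyde, and its ketone ring has no substituent at C6', which favours flavonol over aurone. A6 is one hydrogenolysis from 21.
- **Against:** the condensation that makes A7 and the oxidative closure both expose the flavone unit to alkali, and the closure also to alkaline peroxide; a flavone pyranone ring can be opened under such conditions. The biaryl bond again has to be made beforehand by cross-coupling on a 5'-halo-2',4'-dioxygenated acetophenone.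
- **Comparison:** on regiocontrol it is the equal of the chosen plan, provided the halogenated acetophenone is used. On precedent it is better, since every step is a known reaction type, and on length it is about equal. The chosen plan avoids the biaryl coupling and any strong base after the fragment union, at the price of an untested ring closure. The fallback for the key step draws on this chemistry, with the oxidative closure placed before the biaryl coupling so that the flavone unit never meets alkaline peroxide.

Key step: step 12

Remark on locants: the biaryl bond is C6–C3''' (not C6–C3'), because the carbon on the flavone side belongs to the aryl ring of the flavone unit.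

Assumption: in step 12 the chelated 5''-OH is taken to be acetylated after ring closure; 16, 17 and 18 are therefore drawn with 5''-OH free, and an earlier acetylation would lead to the same product 19.

## Route

Step 1
Reactants: 1 allomaltol (5-hydroxy-2-methyl-4H-pyran-4-one)
Product: 2 6-bromo-5-hydroxy-2-methyl-4H-pyran-4-one
Conditions: NBS, MeCN, 0 °C to rt
Reagents that add atoms: N-bromosuccinimide, O=C1CCC(=O)N1Br
Why: Electrophilic bromination of the enol; the free 5-OH makes its ortho carbon C6 the most nucleophilic position (the site of Mannich and aldol reactions in this ring system), so bromine should enter there and not at C3.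

Step 2
Reactants: 2 6-bromo-5-hydroxy-2-methyl-4H-pyran-4-one
Product: 3 5-benzyloxy-6-bromo-2-methyl-4H-pyran-4-one
Conditions: BnBr, K2CO3, DMF, rt
Reagents that add atoms: benzyl bromide, BrCc1ccccc1
Why: Williamson etherification of the acidic enolic OH; at room temperature the carbonate should not displace the vinylogous acyl bromide.

Step 3
Reactants: 3 5-benzyloxy-6-bromo-2-methyl-4H-pyran-4-one; 4 4-methoxyphenylboronic acid
Product: 5 5-benzyloxy-6-(4-methoxyphenyl)-2-methyl-4H-pyran-4-one
Conditions: Pd(PPh3)4 (5 mol %), Na2CO3, toluene/EtOH/H2O, 85 °C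
Reagents that add atoms: none
Why: Suzuki–Miyaura coupling; the C6–Br bond lies β to the carbonyl and on the oxygen-bearing carbon, so oxidative addition to zerovalent palladium should be fast, and the benzyl ether keeps the enol from binding the metal.

Step 4
Reactants: 5 5-benzyloxy-6-(4-methoxyphenyl)-2-methyl-4H-pyran-4-one
Product: 6 5-benzyloxy-3-iodo-6-(4-methoxyphenyl)-2-methyl-4H-pyran-4-one
Conditions: I2, (NH4)2Ce(NO3)6, MeCN, 60 °C
Reagents that add atoms: iodine, II
Why: Electrophilic iodination at C3, the only unsubstituted ring carbon and the nucleophilic α-carbon of the vinylogous ester; iodine with tetravalent cerium is the reagent pair known to iodinate flavones at C3 in the presence of methoxylated aryl rings, and the anisyl ring here is deactivated by conjugation with the enone.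

Step 5
Reactants: 6 5-benzyloxy-3-iodo-6-(4-methoxyphenyl)-2-methyl-4H-pyran-4-one
Product: 7 tert-butyl [5-benzyloxy-3-iodo-6-(4-methoxyphenyl)-4-oxo-4H-pyran-2-yl]acetate
Conditions: LiN(SiMe3)2 (2.2 equiv), THF, −78 °C; Boc2O, −78 to −20 °C; aq NH4Cl
Reagents that add atoms: di-tert-butyl dicarbonate, CC(C)(C)OC(=O)OC(=O)OC(C)(C)C
Why: Lateral deprotonation and alkoxycarbonylation (a vinylogous Claisen-type C-acylation); the 2-methyl group is vinylogous to the C4 carbonyl and is the only acidic site because C3 is blocked, the silylamide does not exchange the vinyl iodide, and the second equivalent of base absorbs the more acidic product.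

Step 6
Reactants: 8 3-bromo-4-methoxybenzoic acid
Product: 9 3-bromo-4-methoxybenzoyl chloride
Conditions: (COCl)2, DMF (cat.), CH2Cl2, rt
Reagents that add atoms: oxalyl chloride, ClC(=O)C(Cl)=O
Why: Standard acid chloride formation through the Vilsmeier-type chloroiminium catalyst; the aryl bromide and methyl ether are inert.

Step 7
Reactants: 10 2',6'-dihydroxy-4'-methoxyacetophenone; 9 3-bromo-4-methoxybenzoyl chloride
Product: 11 1-(3-bromo-4-methoxyphenyl)-3-(2,6-dihydroxy-4-methoxyphenyl)propane-1,3-dione
Conditions: LiN(SiMe3)2 (4 equiv), THF, −78 to −10 °C; then 9, −78 °C to rt; aq HCl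
Reagents that add atoms: none
Why: Claisen-type C-aroylation of the polylithiated ketone, the direct equivalent of a Baker–Venkataraman sequence; with both phenols held as lithium phenoxides the enolate carbon is the most reactive nucleophile, so the 1,3-diketone should form without O-aroylation.

Step 8
Reactants: 11 1-(3-bromo-4-methoxyphenyl)-3-(2,6-dihydroxy-4-methoxyphenyl)propane-1,3-dione
Product: 12 2-(3-bromo-4-methoxyphenyl)-5-hydroxy-7-methoxy-4H-chromen-4-one
Conditions: H2SO4 (cat.), AcOH, 95 °C
Reagents that add atoms: none
Why: Acid-catalysed cyclodehydration of the 2-hydroxyaryl 1,3-diketone to the flavone; the ketone ring is symmetrical, so either phenol closes to the same product and the other remains as the chelated 5-OH.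

Step 9
Reactants: 12 2-(3-bromo-4-methoxyphenyl)-5-hydroxy-7-methoxy-4H-chromen-4-one
Product: 13 2-(3-ethenyl-4-methoxyphenyl)-5-hydroxy-7-methoxy-4H-chromen-4-one
Conditions: vinylboronic acid pinacol ester, PdCl2(dppf), K2CO3, 1,4-dioxane/H2O, 90 °C
Reagents that add atoms: 2-ethenyl-4,4,5,5-tetramethyl-1,3,2-dioxaborolane, C=CB1OC(C)(C)C(C)(C)O1
Why: Suzuki–Miyaura vinylation of the aryl bromide; the chelated phenol and the flavone ring tolerate aqueous carbonate at this temperature.

Step 10
Reactants: 7 tert-butyl [5-benzyloxy-3-iodo-6-(4-methoxyphenyl)-4-oxo-4H-pyran-2-yl]acetate; 13 2-(3-ethenyl-4-methoxyphenyl)-5-hydroxy-7-methoxy-4H-chromen-4-one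
Product: 14 tert-butyl {5-benzyloxy-3-[(E)-2-[5-(5-hydroxy-7-methoxy-4-oxo-4H-chromen-2-yl)-2-methoxyphenyl]ethenyl]-6-(4-methoxyphenyl)-4-oxo-4H-pyran-2-yl}acetate
Conditions: Pd(OAc)2 (10 mol %), P(o-tol)3, Et3N, DMF, 90 °C
Reagents that add atoms: none
Why: Mizoroki–Heck coupling of the 3-iodopyranone with the styrene; insertion at the terminal carbon and syn β-hydride elimination should give the E alkene, and the weak amine base leaves the acidic CH2 of the ester and the chelated phenol alone.

Step 11
Reactants: 14 tert-butyl {5-benzyloxy-3-[(E)-2-[5-(5-hydroxy-7-methoxy-4-oxo-4H-chromen-2-yl)-2-methoxyphenyl]ethenyl]-6-(4-methoxyphenyl)-4-oxo-4H-pyran-2-yl}acetate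
Product: 15 {5-benzyloxy-3-[(E)-2-[5-(5-hydroxy-7-methoxy-4-oxo-4H-chromen-2-yl)-2-methoxyphenyl]ethenyl]-6-(4-methoxyphenyl)-4-oxo-4H-pyran-2-yl}acetic acid
Conditions: CF3CO2H/CH2Cl2 (1:4), 0 °C to rt; evaporation below 25 °C
Reagents that add atoms: none
Why: Acidolysis of the tert-butyl ester with loss of isobutene; the benzyl ether on O3 is stable to the acid, the alkene is protected from protonation by conjugation with the protonated pyranone, and the acid is kept cold and used at once because it is a vinylogous β-keto acid.

Step 12
Reactants: 15 {5-benzyloxy-3-[(E)-2-[5-(5-hydroxy-7-methoxy-4-oxo-4H-chromen-2-yl)-2-methoxyphenyl]ethenyl]-6-(4-methoxyphenyl)-4-oxo-4H-pyran-2-yl}acetic acid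
Product: 19 7,5''-di-O-acetyl-3-O-benzyl derivative of the target, via mixed acetic anhydride 16 (not isolated), via dienylketene 17 (not isolated), via cyclohexadienone 18 (not isolated)
Conditions: Ac2O, NaOAc, rt, 1 h; then 125 °C
Reagents that add atoms: acetic anhydride, CC(=O)OC(C)=O
Why: Proposed new method: Ac2O should convert 15 at room temperature into the mixed anhydride 16, so that the free vinylogous β-keto acid is never heated; acetate then removes a C8 proton, which is α to the anhydride carbonyl and vinylogous to the C4 carbonyl, and loss of acetate gives the dienylketene 17. In 17 the ketene C7=C8 bond, the pyranone C8a=C4a bond and the (E)-styryl C5=C6 bond form a hexatriene whose central double bond is held cis by the ring, and ring A closes by a thermally allowed, disrotatory six-electron electrocyclisation that joins the ketene carbon C7 to the styryl carbon C6 and gives the cyclohexadienone 18. Enolisation of 18 removes the C6 hydrogen and restores the pyranone C4a=C8a bond inside an aromatic ring A, and Ac2O acetylates O7 and, at this temperature, the chelated 5''-OH. The closest known reaction type is the Ac2O/NaOAc benzannulation of 3,5-dienoic and (2-vinylaryl)acetic acids to aryl acetates, as in the ring-closing step of the Stobbe route to 1-naphthyl acetates, which runs through the same kind of dienylketene; new here is that the central double bond belongs to a 4-pyranone, which is only weakly aromatic and should enter the triene more easily than a benzene bond. The only stereocentre formed, C6 of 18, is transient and is erased on enolisation, so nothing needs stereocontrol. Regiochemistry is fixed by connectivity, because C6 already carries the aryl ring and C7 is the former carboxyl carbon, and the C4 carbonyl oxygen cannot compete for the ketene because C4 is trans to C8 across the C4a=C8a bond. The selectivity that is needed is chemoselectivity for ketene formation and closure over loss of CO2 and over intermolecular C-acetylation at C8; the early formation of 16, the acidity of the C8 protons, the intramolecular closure at a ketene terminus that carries no inward substituent and the E geometry of the styryl group, which keeps the aryl ring outside the closing termini, should secure it.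

Step 13
Reactants: 19 7,5''-di-O-acetyl-3-O-benzyl derivative of the target
Product: 20 3-O-benzyl derivative of the target
Conditions: K2CO3, MeOH/THF, rt
Reagents that add atoms: none
Why: Transesterification of the two aryl acetates with methoxide; aryl acetates cleave far faster than a pyranone ring opens at room temperature, and any material that escaped 5''-O-acetylation in step 12 converges here.

Step 14
Reactants: 20 3-O-benzyl derivative of the target
Product: 21 target
Conditions: H2 (1 atm), Pd/C, THF/MeOH, rt
Reagents that add atoms: none
Why: Hydrogenolysis of the benzyl ether on O3; the chromenone C2=C3 bonds are fully substituted or trisubstituted vinylogous ester bonds and should not be reduced if the reaction is stopped after the uptake of one equivalent.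

## Compound list

1 | allomaltol (5-hydroxy-2-methyl-4H-pyran-4-one) | Cc1cc(=O)c(O)co1 | starting material
2 | 6-bromo-5-hydroxy-2-methyl-4H-pyran-4-one | Cc1cc(=O)c(O)c(Br)o1 | intermediate
3 | 5-benzyloxy-6-bromo-2-methyl-4H-pyran-4-one | Cc1cc(=O)c(OCc2ccccc2)c(Br)o1 | intermediate
4 | 4-methoxyphenylboronic acid | COc1ccc(B(O)O)cc1 | starting material
5 | 5-benzyloxy-6-(4-methoxyphenyl)-2-methyl-4H-pyran-4-one | Cc1cc(=O)c(OCc2ccccc2)c(-c2ccc(OC)cc2)o1 | intermediate
6 | 5-benzyloxy-3-iodo-6-(4-methoxyphenyl)-2-methyl-4H-pyran-4-one | Cc1oc(-c2ccc(OC)cc2)c(OCc2ccccc2)c(=O)c1I | intermediate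
7 | tert-butyl [5-benzyloxy-3-iodo-6-(4-methoxyphenyl)-4-oxo-4H-pyran-2-yl]acetate | CC(C)(C)OC(=O)Cc1oc(-c2ccc(OC)cc2)c(OCc2ccccc2)c(=O)c1I | intermediate
8 | 3-bromo-4-methoxybenzoic acid | COc1ccc(C(=O)O)cc1Br | starting material
9 | 3-bromo-4-methoxybenzoyl chloride | COc1ccc(C(Cl)=O)cc1Br | intermediate
10 | 2',6'-dihydroxy-4'-methoxyacetophenone | CC(=O)c1c(O)cc(OC)cc1O | starting material
11 | 1-(3-bromo-4-methoxyphenyl)-3-(2,6-dihydroxy-4-methoxyphenyl)propane-1,3-dione | COc1ccc(C(=O)CC(=O)c2c(O)cc(OC)cc2O)cc1Br | intermediate
12 | 2-(3-bromo-4-methoxyphenyl)-5-hydroxy-7-methoxy-4H-chromen-4-one | COc1cc(O)c2c(c1)oc(-c1ccc(OC)c(Br)c1)cc2=O | intermediate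
13 | 2-(3-ethenyl-4-methoxyphenyl)-5-hydroxy-7-methoxy-4H-chromen-4-one | COc1cc(O)c2c(c1)oc(-c1ccc(OC)c(C=C)c1)cc2=O | intermediate
14 | tert-butyl {5-benzyloxy-3-[(E)-2-[5-(5-hydroxy-7-methoxy-4-oxo-4H-chromen-2-yl)-2-methoxyphenyl]ethenyl]-6-(4-methoxyphenyl)-4-oxo-4H-pyran-2-yl}acetate | COc1ccc(cc1)-c1oc(CC(=O)OC(C)(C)C)c(/C=C/c2cc(ccc2OC)-c2cc(=O)c3c(O)cc(OC)cc3o2)c(=O)c1OCc1ccccc1 | intermediate
15 | {5-benzyloxy-3-[(E)-2-[5-(5-hydroxy-7-methoxy-4-oxo-4H-chromen-2-yl)-2-methoxyphenyl]ethenyl]-6-(4-methoxyphenyl)-4-oxo-4H-pyran-2-yl}acetic acid | COc1ccc(cc1)-c1oc(CC(=O)O)c(/C=C/c2cc(ccc2OC)-c2cc(=O)c3c(O)cc(OC)cc3o2)c(=O)c1OCc1ccccc1 | intermediate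
16 | mixed anhydride of 15 with acetic acid (not isolated) | COc1ccc(cc1)-c1oc(CC(=O)OC(C)=O)c(/C=C/c2cc(ccc2OC)-c2cc(=O)c3c(O)cc(OC)cc3o2)c(=O)c1OCc1ccccc1 | intermediate
17 | 5-benzyloxy-3-[(E)-2-[5-(5-hydroxy-7-methoxy-4-oxo-4H-chromen-2-yl)-2-methoxyphenyl]ethenyl]-6-(4-methoxyphenyl)-2-(2-oxoethenyl)-4H-pyran-4-one, the dienylketene (not isolated) | COc1ccc(cc1)-c1oc(C=C=O)c(/C=C/c2cc(ccc2OC)-c2cc(=O)c3c(O)cc(OC)cc3o2)c(=O)c1OCc1ccccc1 | intermediate
18 | 3-benzyloxy-6-[5-(5-hydroxy-7-methoxy-4-oxo-4H-chromen-2-yl)-2-methoxyphenyl]-2-(4-methoxyphenyl)-6H-chromene-4,7-dione, racemic at C6 (not isolated) | COc1ccc(cc1)C1=C(OCc2ccccc2)C(=O)C2=CC(c3cc(ccc3OC)-c3cc(=O)c4c(O)cc(OC)cc4o3)C(=O)C=C2O1 | intermediate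
19 | 7-acetoxy-6-[5-(5-acetoxy-7-methoxy-4-oxo-4H-chromen-2-yl)-2-methoxyphenyl]-3-benzyloxy-2-(4-methoxyphenyl)-4H-chromen-4-one | COc1ccc(cc1)-c1oc2cc(OC(C)=O)c(cc2c(=O)c1OCc1ccccc1)-c1cc(ccc1OC)-c1cc(=O)c2c(OC(C)=O)cc(OC)cc2o1 | intermediate
20 | 3-benzyloxy-7-hydroxy-6-[5-(5-hydroxy-7-methoxy-4-oxo-4H-chromen-2-yl)-2-methoxyphenyl]-2-(4-methoxyphenyl)-4H-chromen-4-one | COc1ccc(cc1)-c1oc2cc(O)c(cc2c(=O)c1OCc1ccccc1)-c1cc(ccc1OC)-c1cc(=O)c2c(O)cc(OC)cc2o1 | intermediate
21 | target | COc1ccc(-c2oc3cc(O)c(-c4cc(-c5cc(=O)c6c(O)cc(OC)cc6o5)ccc4OC)cc3c(=O)c2O)cc1 | target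

## Step count and least certain steps

Total: 14 steps. Longest linear sequence: 10 steps (steps 1–5 and 10–14, from 1 to 21); the flavone branch (steps 6–9) joins at step 10.

**Step 12 (key step).** The most likely failure is that loss of CO2 from the acid, or intermolecular C-acetylation at C8 followed by loss of CO2, runs faster than ketene formation and closure. The closure needs the styryl group to rotate into the s-cis arrangement beside a fully substituted pyranone, and that may raise its barrier.

The fallback uses known chemistry, sets out from 12 and returns at 21: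
- Miyaura borylation of 12 (bis(pinacolato)diboron, PdCl2(dppf), KOAc, dioxane) should give 5-hydroxy-7-methoxy-2-[4-methoxy-3-(4,4,5,5-tetramethyl-1,3,2-dioxaborolan-2-yl)phenyl]-4H-chromen-4-one F1.
- The flavonol half would start from commercial 1-(5-bromo-2,4-dihydroxyphenyl)ethanone F2. Benzylation of the non-chelated hydroxyl (BnBr, K2CO3, acetone) gives 1-(4-benzyloxy-5-bromo-2-hydroxyphenyl)ethanone F3.
- Claisen–Schmidt condensation with 4-methoxybenzaldehyde gives (E)-1-(4-benzyloxy-5-bromo-2-hydroxyphenyl)-3-(4-methoxyphenyl)prop-2-en-1-one F4.
- Algar–Flynn–Oyamada oxidation gives 7-benzyloxy-6-bromo-3-hydroxy-2-(4-methoxyphenyl)-4H-chromen-4-one F5, and benzylation gives 3,7-bis(benzyloxy)-6-bromo-2-(4-methoxyphenyl)-4H-chromen-4-one F6.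
- Suzuki–Miyaura coupling of F1 with F6 gives the 3,7-di-O-benzyl derivative F7 of the target, and hydrogenolysis over Pd/C gives 21.

This places the bromine at C6 from the start and keeps the flavone unit away from alkaline peroxide, at the price of a hindered biaryl coupling.

**Step 5.** The most likely failure is acylation on oxygen, a second acylation of the product enolate, or incomplete acylation of a stabilised and sluggish carbanion by Boc2O. The fallback sets out from 6 and returns at 7. The lithiated methyl group is quenched with CO2, the classical trap for lateral carbanions of methylchromones, to give [5-benzyloxy-3-iodo-6-(4-methoxyphenyl)-4-oxo-4H-pyran-2-yl]acetic acid F8. F8 is esterified in the cold with tert-butyl 2,2,2-trichloroacetimidate and catalytic BF3·OEt2 to give 7.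

**Step 10.** The most likely failure is slow alkene insertion at the hindered tetrasubstituted alkenylpalladium centre, so that reductive loss of iodine and catalyst decay win. The fallback sets out from 13 and returns at 14. Cross-metathesis of 13 with vinylboronic acid pinacol ester (second-generation Grubbs catalyst, RuCl2(=CHPh)(H2IMes)(PCy3)) should give 5-hydroxy-7-methoxy-2-{4-methoxy-3-[(E)-2-(4,4,5,5-tetramethyl-1,3,2-dioxaborolan-2-yl)ethenyl]phenyl}-4H-chromen-4-one F9. Suzuki–Miyaura coupling of F9 with 7 (PdCl2(dppf), K3PO4, dioxane/H2O) gives 14 with the E geometry carried in by the boronate.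

**Step 4.** The most likely failure is competing iodination of the anisyl ring ortho to its methoxy group, or oxidative loss of the benzyl ether by tetravalent cerium. The fallback sets out from 3 and returns at 14:
- The halogen is introduced before any electron-rich arene is present: NBS on 3 should give 5-benzyloxy-3,6-dibromo-2-methyl-4H-pyran-4-one F10.
- Site-selective Suzuki–Miyaura coupling with 4 at C6 gives 5-benzyloxy-3-bromo-6-(4-methoxyphenyl)-2-methyl-4H-pyran-4-one F11. The C6–Br bond, β to the carbonyl and on the oxygen-bearing carbon, should undergo oxidative addition faster than the C3–Br bond.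
- Lateral alkoxycarbonylation as in step 5 gives tert-butyl [5-benzyloxy-3-bromo-6-(4-methoxyphenyl)-4-oxo-4H-pyran-2-yl]acetate F12.
- Heck coupling of F12 with 13 gives 14.

## Further compounds

F1 | step 12 | 5-hydroxy-7-methoxy-2-[4-methoxy-3-(4,4,5,5-tetramethyl-1,3,2-dioxaborolan-2-yl)phenyl]-4H-chromen-4-one | COc1cc(O)c2c(c1)oc(-c1ccc(OC)c(B3OC(C)(C)C(C)(C)O3)c1)cc2=O
F2 | step 12 | 1-(5-bromo-2,4-dihydroxyphenyl)ethanone (purchased) | CC(=O)c1cc(Br)c(O)cc1O
F3 | step 12 | 1-(4-benzyloxy-5-bromo-2-hydroxyphenyl)ethanone | CC(=O)c1cc(Br)c(OCc2ccccc2)cc1O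
F4 | step 12 | (E)-1-(4-benzyloxy-5-bromo-2-hydroxyphenyl)-3-(4-methoxyphenyl)prop-2-en-1-one | COc1ccc(/C=C/C(=O)c2cc(Br)c(OCc3ccccc3)cc2O)cc1
F5 | step 12 | 7-benzyloxy-6-bromo-3-hydroxy-2-(4-methoxyphenyl)-4H-chromen-4-one | COc1ccc(cc1)-c1oc2cc(OCc3ccccc3)c(Br)cc2c(=O)c1O
F6 | step 12 | 3,7-bis(benzyloxy)-6-bromo-2-(4-methoxyphenyl)-4H-chromen-4-one | COc1ccc(cc1)-c1oc2cc(OCc3ccccc3)c(Br)cc2c(=O)c1OCc1ccccc1
F7 | step 12 | 3,7-di-O-benzyl derivative of the target | COc1ccc(cc1)-c1oc2cc(OCc3ccccc3)c(cc2c(=O)c1OCc1ccccc1)-c1cc(ccc1OC)-c1cc(=O)c2c(O)cc(OC)cc2o1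
F8 | step 5 | [5-benzyloxy-3-iodo-6-(4-methoxyphenyl)-4-oxo-4H-pyran-2-yl]acetic acid | OC(=O)Cc1oc(-c2ccc(OC)cc2)c(OCc2ccccc2)c(=O)c1I
F9 | step 10 | 5-hydroxy-7-methoxy-2-{4-methoxy-3-[(E)-2-(4,4,5,5-tetramethyl-1,3,2-dioxaborolan-2-yl)ethenyl]phenyl}-4H-chromen-4-one | COc1cc(O)c2c(c1)oc(-c1ccc(OC)c(/C=C/B3OC(C)(C)C(C)(C)O3)c1)cc2=O
F10 | step 4 | 5-benzyloxy-3,6-dibromo-2-methyl-4H-pyran-4-one | Cc1c(Br)c(=O)c(OCc2ccccc2)c(Br)o1
F11 | step 4 | 5-benzyloxy-3-bromo-6-(4-methoxyphenyl)-2-methyl-4H-pyran-4-one | Cc1c(Br)c(=O)c(OCc2ccccc2)c(-c2ccc(OC)cc2)o1
F12 | step 4 | tert-butyl [5-benzyloxy-3-bromo-6-(4-methoxyphenyl)-4-oxo-4H-pyran-2-yl]acetate | CC(C)(C)OC(=O)Cc1oc(-c2ccc(OC)cc2)c(OCc2ccccc2)c(=O)c1Br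
A1 | alternative 1 | 2-[3-(4-hydroxy-2-triisopropylsilyloxyphenyl)-4-methoxyphenyl]-5,7-dimethoxychromen-4-one | Oc1ccc(c(O[Si](C(C)C)(C(C)C)C(C)C)c1)-c1cc(ccc1OC)-c1cc(=O)c2c(OC)cc(OC)cc2o1
A2 | alternative 1 | 2-[5-(5,7-dimethoxy-4-oxo-4H-chromen-2-yl)-2-methoxyphenyl]cyclobut-2-en-1-one | O=C1CC=C1c1cc(ccc1OC)-c1cc(=O)c2c(OC)cc(OC)cc2o1
A3 | alternative 1 | (triisopropylsilyloxy)acetylene | C#CO[Si](C(C)C)(C(C)C)C(C)C
A4 | alternative 2 | 3,7,5''-tri-O-benzyl derivative of the target | COc1cc(OCc2ccccc2)c2c(c1)oc(cc2=O)-c1ccc(OC)c(c1)-c1cc2c(=O)c(OCc3ccccc3)c(-c3ccc(OC)cc3)oc2cc1OCc1ccccc1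
A5 | alternative 2 | 3-benzyloxy-5-methoxy-2-[2-(triphenyl-λ5-phosphanylidene)acetyl]phenyl 3-[3,7-bis(benzyloxy)-2-(4-methoxyphenyl)-4-oxo-4H-chromen-6-yl]-4-methoxybenzoate | COc1cc(OCc2ccccc2)c(C(=O)C=P(c2ccccc2)(c2ccccc2)c2ccccc2)c(OC(=O)c2ccc(OC)c(c2)-c2cc3c(=O)c(OCc4ccccc4)c(-c4ccc(OC)cc4)oc3cc2OCc2ccccc2)c1
A6 | alternative 3 | 7,5''-di-O-benzyl derivative of the target | COc1ccc(cc1)-c1oc2cc(OCc3ccccc3)c(cc2c(=O)c1O)-c1cc(ccc1OC)-c1cc(=O)c2c(OCc3ccccc3)cc(OC)cc2o1
A7 | alternative 3 | (E)-1-{4-benzyloxy-5-[5-(5-benzyloxy-7-methoxy-4-oxo-4H-chromen-2-yl)-2-methoxyphenyl]-2-hydroxyphenyl}-3-(4-methoxyphenyl)prop-2-en-1-one | COc1ccc(/C=C/C(=O)c2cc(c(OCc3ccccc3)cc2O)-c2cc(ccc2OC)-c2cc(=O)c3c(OCc4ccccc4)cc(OC)cc3o2)cc1
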